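The halves are joined at C1–C13′ and C3–C11′ by a silver-induced (4+3) cycloaddition of cyclopentadiene 18 with the cyclic chloro-alkoxyallyl cation from 34, in which O-8′ ties C12′ into a ring. The resulting bicyclo[3.2.1]octene 36 holds C12′ as a hemiketal, beside the C11′–Cl bond, inside the six-membered ring C1–C13′–C12′–C11′–C3–C2. The key step exploits that C11′ is both the lactone α-carbon and a norbornene ring atom: a quasi-Favorskii 1,2-shift of C13′ from C12′ to C11′ contracts this ring to the cyclopentane C1–C13′–C11′–C3–C2, extrudes C12′ as the carbonyl of the spiro γ-lactone and sets quaternary C11′ by inversion.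

Key step: step 26

Remark: C1–C15 (guaianolide half) and C1′–C15′ (1,10-seco-eudesmanolide half) follow sesquiterpene numbering; centres that later become sp2 or are lost (acetal and hemiketal carbons, C3, C4 and C11 of the selenides, C11′ of 26 and 32) are carried as mixtures and left undefined in the SMILES.

**Guaianolide diene (steps 1–12)**

Step 1
Reactants: 1 cyclopentane-1,3-dione; 2 (E)-but-2-enal
Product: 4 (4S)-2-methoxy-4-methyl-3,4,6,7-tetrahydrocyclopenta[b]pyran-5(2H)-one, via lactol 3 (not isolated)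
Conditions: (R)-α,α-diphenylprolinol trimethylsilyl ether (10 mol %), PhCO2H (10 mol %), CH2Cl2, 0 °C; then MeOH, PPTS, 4 Å MS, rt
Reagents that add atoms: methanol, CO
Why: Iminium-catalysed organocatalytic Michael addition of the 1,3-dione, in which the diphenyl(silyloxy)methyl group of the (R)-catalyst shields one enal face so that C1 adds to the other and sets C10 as S, after which the adduct closes to lactol 3 and Fischer acetalisation fixes it as the cyclic vinylogous ester.

Step 2
Reactants: 4 methyl acetal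
Product: 5 (4S)-2-methoxy-4,6-dimethyl-3,4,6,7-tetrahydrocyclopenta[b]pyran-5(2H)-one
Conditions: LiN(iPr)2, THF, −78 °C; MeI
Reagents that add atoms: iodomethane, CI
Why: Kinetic α′-enolate alkylation of the vinylogous ester (Stork–Danheiser alkylation) places the future C15 methyl on C4; the new centre is uncontrolled and need not be controlled because C4 becomes sp2 in step 12.

Step 3
Reactants: 5 dimethyl vinylogous ester
Product: 6 3-allyl-4-methyl-2-[(2S)-4-oxobutan-2-yl]cyclopent-2-en-1-one
Conditions: CH2=CHCH2MgBr, THF, −78 → 0 °C; then 1 M HCl, THF, 0 °C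
Reagents that add atoms: allylmagnesium bromide, C=CC[Mg]Br; water, O
Why: 1,2-Addition to the vinylogous ester followed by acid hydrolysis (Stork–Danheiser transposition) moves the carbonyl to C2, creates the C1=C5 enone carrying the allyl group (C6, C7) on C5 and releases the C8 aldehyde from the acetal.

Step 4
Reactants: 6 enone aldehyde
Product: 7 3-allyl-4-methyl-2-[(2S)-pent-4-en-2-yl]cyclopent-2-en-1-one
Conditions: Ph3PCH3Br, KN(SiMe3)2, THF, −78 → 0 °C
Reagents that add atoms: methylenetriphenylphosphorane, C=P(c1ccccc1)(c1ccccc1)c1ccccc1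
Why: Wittig methylenation, the aldehyde reacting far faster than the hindered, fully substituted cyclopentenone carbonyl.

Step 5
Reactants: 7 triene
Product: 8 (8S)-3,8-dimethyl-3,4,7,8-tetrahydroazulen-1(2H)-one
Conditions: second-generation Grubbs catalyst (5 mol %), CH2Cl2 (high dilution), 40 °C
Reagents that add atoms: none
Why: Ring-closing metathesis of the two monosubstituted alkenes closes the seven-membered ring at C7=C8, the tetrasubstituted enone alkene being inert.

Step 6
Reactants: 8 hydroazulenone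
Product: 9 7α,8α-epoxide of 8
Conditions: mCPBA, NaHCO3, CH2Cl2, 0 °C
Reagents that add atoms: 3-chloroperbenzoic acid, OOC(=O)c1cccc(Cl)c1
Why: Prilezhaev epoxidation of the only electron-rich alkene (the enone C1=C5 is deactivated), from the face opposite the C10 methyl group, should give the α-epoxide.

Step 7
Reactants: 9 epoxy enone
Product: 10 3-(phenylselanyl) epoxy enone
Conditions: LiN(iPr)2, THF, −78 °C; PhSeCl
Reagents that add atoms: benzeneselenenyl chloride, Cl[Se]c1ccccc1
Why: Kinetic α′-enolate selenenylation at C3 anti to the C4 methyl group puts selenium syn to H-4, as the later syn-elimination requires.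

Step 8
Reactants: 10 seleno enone
Product: 11 2β-hydroxy-3-(phenylselanyl) epoxide
Conditions: (S)-Me-CBS oxazaborolidine (20 mol %), catecholborane, toluene, −78 °C
Reagents that add atoms: none
Why: Corey–Bakshi–Shibata reduction in which, with the fully substituted enone carbon C1 as the large group, the (S)-catalyst should deliver hydride to the α-face and set C2 (2β-OH) under reagent control, leaving epoxide and selenide untouched.

Step 9
Reactants: 12 2-bromopropanoic acid; 13 diphenyl diselenide
Product: 14 2-(phenylselanyl)propanoic acid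
Conditions: NaBH4, EtOH, 0 °C; then 12, NaHCO3, rt; HCl work-up
Reagents that add atoms: none
Why: Borohydride cleaves the diselenide to the selenolate, which displaces bromide from the α-bromo carboxylate (SN2).

Step 10
Reactants: 11 epoxy alcohol; 14 2-(phenylselanyl)propanoic acid
Product: 15 2β-hydroxy-3,11-bis(phenylselanyl)guai-1(5)-en-12,8α-olide
Conditions: 14, LiN(iPr)2 (excess), THF, 0 °C; 11, 50 °C; then AcOH, 50 °C
Reagents that add atoms: none
Why: Anti SN2 opening of the epoxide by the α-seleno carboxylate dianion at C7, the carbon less shielded on its β-face by the C10 methyl group, followed by lactonisation gives the trans-fused lactone with inversion at C7 and retention at C8 (selenide-based α-methylene lactone annulation).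

Step 11
Reactants: 15 hydroxy lactone
Product: 16 2β-acetoxy-3,11-bis(phenylselanyl)guai-1(5)-en-12,8α-olide
Conditions: Ac2O, pyridine, DMAP (cat.), CH2Cl2, 0 °C
Reagents that add atoms: acetic anhydride, CC(=O)OC(C)=O
Why: Standard acylation of the secondary allylic alcohol.

Step 12
Reactants: 16 bis-selenide
Product: 18 (2R,7R,8S,10S)-2β-acetoxyguaia-1(5),3,11(13)-trien-12,8α-olide, via bis-selenoxide 17 (not isolated)
Conditions: H2O2 (30 % aq.), pyridine, CH2Cl2, −20 → 0 °C; cold work-up, used at once
Reagents that add atoms: none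
Why: Selenide oxidation and syn-selenoxide elimination, the C11 selenoxide eliminating towards the methyl group and the C3 selenoxide towards H-4 and not towards the acetoxy-bearing C2, should unveil the α-methylene lactone and the labile 5-acetoxycyclopentadiene below 0 °C.

**Seco-eudesmane cation precursor (steps 13–24)**

Step 13
Reactants: 19 pent-4-en-1-ol
Product: 20 triisopropyl(pent-4-en-1-yloxy)silane
Conditions: iPr3SiCl, imidazole, DMF, rt
Reagents that add atoms: chlorotriisopropylsilane, CC(C)[Si](Cl)(C(C)C)C(C)C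
Why: Silylation of the primary alcohol with a group that survives acid, base and dissolving metal.

Step 14
Reactants: 20 silyl ether; 2 (E)-but-2-enal
Product: 21 (E)-6-[(triisopropylsilyl)oxy]hex-2-enal
Conditions: second-generation Hoveyda–Grubbs catalyst (2 mol %), excess 2, CH2Cl2, 40 °C
Reagents that add atoms: none
Why: Olefin cross-metathesis with crotonaldehyde gives the (E)-enal.

Step 15
Reactants: 21 enal; 22 (4-methoxy-2-methylphenyl)boronic acid
Product: 23 (3R)-3-(4-methoxy-2-methylphenyl)-6-[(triisopropylsilyl)oxy]hexanal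
Conditions: [RhCl(C2H4)2]2 (2.5 mol %), (S,S)-2,5-diphenylbicyclo[2.2.2]octa-2,5-diene (5.5 mol %), KOH (cat.), 1,4-dioxane/H2O, 30 °C
Reagents that add atoms: none
Why: Rhodium-catalysed asymmetric conjugate arylation (Hayashi–Miyaura reaction), with the diene-ligand enantiomer chosen so that the aryl group adds to the enal face giving 3R, which becomes 4′S once the formyl carbon is removed.

Step 16
Reactants: 23 β-aryl aldehyde
Product: 24 triisopropyl{[(4S)-4-(4-methoxy-2-methylphenyl)pentyl]oxy}silane
Conditions: Rh(dppp)2Cl (5 mol %), xylene, 140 °C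
Reagents that add atoms: none
Why: Tsuji–Wilkinson decarbonylation turns CH2CHO into the C15′ methyl group without touching the β-stereocentre.

Step 17
Reactants: 24 anisole
Product: 25 triisopropyl{[(4S)-4-(4-methoxy-2-methylcyclohexa-1,4-dien-1-yl)pentyl]oxy}silane
Conditions: Li, NH3(l), THF, t-BuOH, −78 → −33 °C; NH4Cl
Reagents that add atoms: none
Why: Birch reduction keeps the methoxy and both alkyl groups on sp2 carbons, so the 2,5-dihydroanisole with the tetrasubstituted C5′=C10′ alkene and the C8′=C7′ enol ether is the expected product and no ring stereocentre is created.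

Step 18
Reactants: 25 dihydroanisole
Product: 26 ethyl 1-methoxy-3-methyl-4-[(2S)-5-(triisopropylsilyloxy)pentan-2-yl]bicyclo[4.1.0]hept-3-ene-7-carboxylate
Conditions: ethyl diazoacetate (slow addition), CuOTf·0.5C6H6 (2 mol %), (S,S)-tert-butyl-bis(oxazoline) (2.2 mol %), CH2Cl2, 0 °C → rt
Reagents that add atoms: ethyl diazoacetate, CCOC(=O)C=[N+]=[N-]
Why: Catalyst-controlled copper-carbenoid cyclopropanation occurs at the electron-rich enol ether and not at the hindered tetrasubstituted alkene, the ligand enantiomer being chosen so that C11′ adds to the face of C7′ that gives (1R)-27.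

Step 19
Reactants: 26 methoxycyclopropane ester
Product: 27 ethyl 2-{(1R)-4-methyl-2-oxo-5-[(2S)-5-(triisopropylsilyloxy)pentan-2-yl]cyclohex-4-en-1-yl}acetate
Conditions: 1 M HCl, THF, 0 °C → rt (short)
Reagents that add atoms: water, O
Why: Acid opens the donor–acceptor cyclopropane at the C8′–C11′ bond (retro-aldol-type ring opening) to the γ-keto ester, the C7′–C11′ bond and the C7′ configuration being retained.

Step 20
Reactants: 27 keto ester
Product: 29 (3aR,7aR)-6-methyl-5-[(2S)-5-(triisopropylsilyloxy)pentan-2-yl]-3a,4,7,7a-tetrahydro-1-benzofuran-2(3H)-one, via cis-hydroxy ester 28 (not isolated)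
Conditions: LiBH(s-Bu)3, THF, −78 °C; NH4Cl; then PPTS, toluene, 60 °C
Reagents that add atoms: none
Why: The bulky hydride attacks the ketone anti to the C7′ side chain (equatorial attack) to give the cis-alcohol, which lactonises to the cis-fused γ-lactone and so sets C8′.

Step 21
Reactants: 29 cis-lactone
Product: 30 (3aS,4S,7aR)-4-hydroxy lactone (6′α-OH)
Conditions: SeO2 (0.5 equiv.), t-BuOOH, CH2Cl2, rt
Reagents that add atoms: tert-butyl hydroperoxide, CC(C)(C)OO
Why: Riley allylic hydroxylation (ene reaction then [2,3]-shift) should occur at C6′, the allylic CH2 not deactivated by an adjacent C–O bond, from the convex face of the cis-fused bicycle, giving the alcohol trans to the lactone ring bonds.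

Step 22
Reactants: 30 allylic alcohol
Product: 31 4-O-tert-butyldimethylsilyl ether of 30
Conditions: t-BuMe2SiOTf, 2,6-lutidine, CH2Cl2, −40 °C
Reagents that add atoms: tert-butyldimethylsilyl trifluoromethanesulfonate, CC(C)(C)[Si](C)(C)OS(=O)(=O)C(F)(F)F
Why: Silylation of the hindered secondary alcohol with the reactive triflate.

Step 23
Reactants: 31 silyl ether lactone
Product: 33 3,3-dichloro lactone (C11′Cl2), via monochlorolactone 32 (not isolated)
Conditions: LiN(SiMe3)2, THF, −78 °C, then N-chlorosuccinimide; repeated once in the same flask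
Reagents that add atoms: N-chlorosuccinimide, ClN1C(=O)CCC1=O
Why: Stepwise electrophilic chlorination of the lactone enolate, the α-chloro lactone being more acidic than its parent so that the second chlorine also enters at C11′.

Step 24
Reactants: 33 dichloro lactone
Product: 34 3,3-dichloro-2-methylidene-hexahydrobenzofuran (C12′=C13′H2)
Conditions: Cp2TiMe2, toluene, 65 °C, dark; filtered through basic alumina and used at once
Reagents that add atoms: dimethyltitanocene, C[Ti](C)(C1C=CC=C1)C1C=CC=C1
Why: Petasis methylenation converts the activated lactone carbonyl into the exocyclic enol ether and adds C13′, giving an allylic gem-dichloride that is primed for ionisation.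

**Union and end game (steps 25–28)**

Step 25
Reactants: 34 dichloro enol ether; 18 acetoxycyclopentadiene
Product: 36 chloro hemiketal (bicyclo[3.2.1]octene), via oxocarbenium salt 35 (not isolated)
Conditions: AgBF4, 2,6-di-tert-butyl-4-methylpyridine, freshly made 18, CH2Cl2, −78 → −40 °C; then aqueous NaHCO3
Reagents that add atoms: water, O
Why: Silver tetrafluoroborate abstracts one chloride to give a 1-chloro-2-alkoxyallyl cation whose (4+3) cycloaddition forms C1–C13′ and C3–C11′, the diene reacting on its α-face anti to the 2-acetoxy and C10 methyl groups, the cation on the convex face of its cis-fused bicycle (compact transition state), the hindered chloro terminus bonding to the unsubstituted diene carbon C3 to avoid a quaternary–quaternary bond, and water then trapping the oxocarbenium ion as the hemiketal.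

Step 26
Reactants: 36 chloro hemiketal
Product: 38 1′-O-triisopropylsilyl-6′-O-tert-butyldimethylsilyl-1′-O-deacetyl target, via potassium hemiketal oxide 37 (not isolated)
Conditions: KN(SiMe3)2 (1.05 equiv.), THF, −78 → 0 °C
Reagents that add atoms: none
Why: Deprotonation of the hemiketal gives oxide 37, and as its C12′=O bond forms the C12′–C13′ σ-bond, held antiperiplanar to C11′–Cl, migrates to C11′ and expels chloride in a concerted semibenzilic (quasi-Favorskii) rearrangement. The closest known reaction is the alkoxide-triggered quasi-Favorskii ring contraction of α-halo ketone (4+3) cycloadducts to norbornenes, here run on the isolated cyclic hemiketal. One ring is closed: the cyclopentane C1–C13′–C11′–C3–C2 arises from the six-membered ring C1–C13′–C12′–C11′–C3–C2 by a 1,2-alkyl shift with backside displacement (3-exo-tet geometry), while the γ-lactone ring is already in place and only gains its carbonyl. The single new stereocentre C11′ is set by inversion at the C–Cl carbon, so it is dictated by the configuration of 36 (chloride on the concave face of the tetrahydrofuran ring, C3 on the convex face). The step needs this migration to outrun epoxide closure or elimination, which the substrate secures because one equivalent of base is consumed by the hemiketal, the anomers equilibrate through the ring-opened keto alkoxide, and only C13′ can reach the σ* orbital of C11′–Cl in the rigid bicycle.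

Step 27
Reactants: 38 bis-silyl ether
Product: 39 1′-O-deacetyl target (1′,6′-diol)
Conditions: HF·pyridine, pyridine, THF, 0 °C → rt
Reagents that add atoms: none
Why: Fluoride-mediated cleavage of both silyl ethers under buffered conditions that leave the acetate and both lactones intact.

Step 28
Reactants: 39 diol
Product: 40 CNP0211028.3
Conditions: AcCl (1.1 equiv.), 2,4,6-collidine, CH2Cl2, −78 °C
Reagents that add atoms: acetyl chloride, CC(Cl)=O
Why: Selective acylation, the primary C1′ hydroxyl reacting much faster than the secondary allylic C6′ hydroxyl flanked by a tetrasubstituted alkene carbon and C7′.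

**Compound list**

1 | cyclopentane-1,3-dione | O=C1CCC(=O)C1 | starting material
2 | (E)-but-2-enal | C/C=C/C=O | starting material
3 | (4S)-2-hydroxy-4-methyl-3,4,6,7-tetrahydrocyclopenta[b]pyran-5(2H)-one (anomers) | OC1C[C@H](C)C2=C(O1)CCC2=O | intermediate
4 | (4S)-2-methoxy-4-methyl-3,4,6,7-tetrahydrocyclopenta[b]pyran-5(2H)-one (anomers) | COC1C[C@H](C)C2=C(O1)CCC2=O | intermediate
5 | (4S)-2-methoxy-4,6-dimethyl-3,4,6,7-tetrahydrocyclopenta[b]pyran-5(2H)-one (mixture at C2, C6) | COC1C[C@H](C)C2=C(O1)CC(C)C2=O | intermediate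
6 | 3-allyl-4-methyl-2-[(2S)-4-oxobutan-2-yl]cyclopent-2-en-1-one (C4 epimers) | O=CC[C@H](C)C1=C(CC=C)C(C)CC1=O | intermediate
7 | 3-allyl-4-methyl-2-[(2S)-pent-4-en-2-yl]cyclopent-2-en-1-one (C4 epimers) | C=CC[C@H](C)C1=C(CC=C)C(C)CC1=O | intermediate
8 | (8S)-3,8-dimethyl-3,4,7,8-tetrahydroazulen-1(2H)-one (C3 epimers) | C[C@H]1CC=CCC2=C1C(=O)CC2C | intermediate
9 | 5,6-epoxide of 8, oxirane trans to the 8-methyl group (7α,8α-epoxide in guaiane numbering) | C[C@H]1C[C@@H]3O[C@@H]3CC2=C1C(=O)CC2C | intermediate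
10 | 2-(phenylselanyl) derivative of 9, selenium trans to the 3-methyl group | C[C@H]1C[C@@H]3O[C@@H]3CC2=C1C(=O)C([Se]c4ccccc4)C2C | intermediate
11 | (1S)-1-hydroxy compound from 10 (guaiane 2β-OH, cis to the C10 methyl group) | C[C@H]1C[C@@H]3O[C@@H]3CC2=C1[C@H](O)C([Se]c4ccccc4)C2C | intermediate
12 | 2-bromopropanoic acid | CC(Br)C(O)=O | starting material
13 | diphenyl diselenide | c1ccc(cc1)[Se][Se]c1ccccc1 | starting material
14 | 2-(phenylselanyl)propanoic acid | CC([Se]c1ccccc1)C(O)=O | intermediate
15 | (7S,8S,10S)-2β-hydroxy-3,11-bis(phenylselanyl)guai-1(5)-en-12,8α-olide (trans-fused lactone; mixture at C3, C4, C11) | CC1([Se]c5ccccc5)C(=O)O[C@H]2C[C@H](C)C3=C(C[C@H]12)C(C)C([Se]c4ccccc4)[C@H]3O | intermediate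
16 | 2-O-acetate of 15 | CC1([Se]c5ccccc5)C(=O)O[C@H]2C[C@H](C)C3=C(C[C@H]12)C(C)C([Se]c4ccccc4)[C@H]3OC(C)=O | intermediate
17 | bis(selenoxide) of 16 | CC1([Se](=O)c5ccccc5)C(=O)O[C@H]2C[C@H](C)C3=C(C[C@H]12)C(C)C([Se](=O)c4ccccc4)[C@H]3OC(C)=O | intermediate
18 | (2R,7R,8S,10S)-2β-acetoxyguaia-1(5),3,11(13)-trien-12,8α-olide | C=C1C(=O)O[C@H]2C[C@H](C)C3=C(C[C@H]12)C(C)=C[C@H]3OC(C)=O | intermediate
19 | pent-4-en-1-ol | C=CCCCO | starting material
20 | triisopropyl(pent-4-en-1-yloxy)silane | C=CCCCO[Si](C(C)C)(C(C)C)C(C)C | intermediate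
21 | (E)-6-[(triisopropylsilyl)oxy]hex-2-enal | O=C/C=C/CCCO[Si](C(C)C)(C(C)C)C(C)C | intermediate
22 | (4-methoxy-2-methylphenyl)boronic acid | COc1ccc(B(O)O)c(C)c1 | starting material
23 | (3R)-3-(4-methoxy-2-methylphenyl)-6-[(triisopropylsilyl)oxy]hexanal | COc1ccc([C@@H](CC=O)CCCO[Si](C(C)C)(C(C)C)C(C)C)c(C)c1 | intermediate
24 | triisopropyl{[(4S)-4-(4-methoxy-2-methylphenyl)pentyl]oxy}silane | COc1ccc([C@@H](C)CCCO[Si](C(C)C)(C(C)C)C(C)C)c(C)c1 | intermediate
25 | triisopropyl{[(4S)-4-(4-methoxy-2-methylcyclohexa-1,4-dien-1-yl)pentyl]oxy}silane | COC1=CCC([C@@H](C)CCCO[Si](C(C)C)(C(C)C)C(C)C)=C(C)C1 | intermediate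
26 | ethyl 1-methoxy-3-methyl-4-[(2S)-5-(triisopropylsilyloxy)pentan-2-yl]bicyclo[4.1.0]hept-3-ene-7-carboxylate (cyclopropane on the face leading to (1R)-27; ester epimers) | CCOC(=O)C1[C@H]2CC([C@@H](C)CCCO[Si](C(C)C)(C(C)C)C(C)C)=C(C)C[C@@]12OC | intermediate
27 | ethyl 2-{(1R)-4-methyl-2-oxo-5-[(2S)-5-(triisopropylsilyloxy)pentan-2-yl]cyclohex-4-en-1-yl}acetate | CCOC(=O)C[C@H]1CC([C@@H](C)CCCO[Si](C(C)C)(C(C)C)C(C)C)=C(C)CC1=O | intermediate
28 | cis-2-hydroxy compound from 27 (hydroxyl cis to the CH2CO2Et group) | CCOC(=O)C[C@H]1CC([C@@H](C)CCCO[Si](C(C)C)(C(C)C)C(C)C)=C(C)C[C@H]1O | intermediate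
29 | (3aR,7aR)-6-methyl-5-[(2S)-5-(triisopropylsilyloxy)pentan-2-yl]-3a,4,7,7a-tetrahydro-1-benzofuran-2(3H)-one (cis-fused) | O=C1O[C@@H]2CC(C)=C([C@@H](C)CCCO[Si](C(C)C)(C(C)C)C(C)C)C[C@@H]2C1 | intermediate
30 | (3aS,4S,7aR)-4-hydroxy derivative of 29 (6′α-OH, trans to the lactone ring bonds) | O=C1O[C@@H]2CC(C)=C([C@@H](C)CCCO[Si](C(C)C)(C(C)C)C(C)C)[C@@H](O)[C@@H]2C1 | intermediate
31 | 4-O-tert-butyldimethylsilyl ether of 30 | O=C1O[C@@H]2CC(C)=C([C@@H](C)CCCO[Si](C(C)C)(C(C)C)C(C)C)[C@@H](O[Si](C)(C)C(C)(C)C)[C@@H]2C1 | intermediate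
32 | 3-chloro derivative of 31 (C3 epimers) | O=C1O[C@@H]2CC(C)=C([C@@H](C)CCCO[Si](C(C)C)(C(C)C)C(C)C)[C@@H](O[Si](C)(C)C(C)(C)C)[C@@H]2C1Cl | intermediate
33 | 3,3-dichloro derivative of 31 | O=C1O[C@@H]2CC(C)=C([C@@H](C)CCCO[Si](C(C)C)(C(C)C)C(C)C)[C@@H](O[Si](C)(C)C(C)(C)C)[C@@H]2C1(Cl)Cl | intermediate
34 | 2-methylidene analogue of 33 (3,3-dichloro-2-methylidene-2,3,3a,4,7,7a-hexahydro-1-benzofuran) | C=C1O[C@@H]2CC(C)=C([C@@H](C)CCCO[Si](C(C)C)(C(C)C)C(C)C)[C@@H](O[Si](C)(C)C(C)(C)C)[C@@H]2C1(Cl)Cl | intermediate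
35 | (4+3) cycloadduct as oxocarbenium tetrafluoroborate (C12′=O+ in the bicyclo[3.2.1]octene) | C=C1C(=O)O[C@H]2C[C@H](C)[C@@]34CC5=[O+][C@@H]6CC(C)=C([C@@H](C)CCCO[Si](C(C)C)(C(C)C)C(C)C)[C@@H](O[Si](C)(C)C(C)(C)C)[C@@H]6[C@@]5(Cl)[C@@H](C(C)=C3C[C@H]12)[C@H]4OC(C)=O.F[B-](F)(F)F | intermediate
36 | chloro hemiketal: bicyclo[3.2.1]oct-6-ene with bridges C2(OAc), C4=C5 and C13′H2–C12′(OH)(O-8′)–C11′(Cl) (anomers) | C=C1C(=O)O[C@H]2C[C@H](C)[C@@]34CC5(O)O[C@@H]6CC(C)=C([C@@H](C)CCCO[Si](C(C)C)(C(C)C)C(C)C)[C@@H](O[Si](C)(C)C(C)(C)C)[C@@H]6[C@@]5(Cl)[C@@H](C(C)=C3C[C@H]12)[C@H]4OC(C)=O | intermediate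
37 | potassium oxide of hemiketal 36 | C=C1C(=O)O[C@H]2C[C@H](C)[C@@]34CC5([O-])O[C@@H]6CC(C)=C([C@@H](C)CCCO[Si](C(C)C)(C(C)C)C(C)C)[C@@H](O[Si](C)(C)C(C)(C)C)[C@@H]6[C@@]5(Cl)[C@@H](C(C)=C3C[C@H]12)[C@H]4OC(C)=O.[K+] | intermediate
38 | 1′-O-triisopropylsilyl-6′-O-tert-butyldimethylsilyl-1′-O-deacetyl target | C=C1C(=O)O[C@H]2C[C@H](C)[C@@]34C[C@]5(C(=O)O[C@@H]6CC(C)=C([C@@H](C)CCCO[Si](C(C)C)(C(C)C)C(C)C)[C@@H](O[Si](C)(C)C(C)(C)C)[C@@H]65)[C@@H](C(C)=C3C[C@H]12)[C@H]4OC(C)=O | intermediate
39 | 1′-O-deacetyl target (1′,6′-diol) | C=C1C(=O)O[C@H]2C[C@H](C)[C@@]34C[C@]5(C(=O)O[C@@H]6CC(C)=C([C@@H](C)CCCO)[C@@H](O)[C@@H]65)[C@@H](C(C)=C3C[C@H]12)[C@H]4OC(C)=O | intermediate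
40 | CNP0211028.3 | C=C1C(=O)O[C@H]2C[C@H](C)[C@@]34C[C@]5(C(=O)O[C@@H]6CC(C)=C([C@@H](C)CCCOC(C)=O)[C@@H](O)[C@@H]65)[C@@H](C(C)=C3C[C@H]12)[C@H]4OC(C)=O | target

**Count and risks**

Total step count: 28. Longest linear sequence: 16 (steps 13–28).

Steps most likely to fail:

Step 25. The intermolecular cationic cycloaddition may lose regio- or facial control, the acetoxycyclopentadiene may undergo 1,5-hydrogen shift before it is trapped, or 34 may ionise and eliminate unproductively. The fallback sets out from 33 and uses an open-chain oxyallyl cation generated from a halo ketone with amine base in trifluoroethanol. MeLi at −78 °C should add once to 33 to give the methyl hemiketal F1. Et3SiOTf and 2,6-lutidine should silylate the open hydroxy ketone tautomer at the secondary C8′ hydroxyl to give the dichloromethyl ketone F2. With 18 in CF3CH2OH/Et3N at 0 °C, F2 should lose HCl to a chloro-oxyallyl cation, and its (4+3) cycloaddition should give the α-chloro ketone cycloadduct F3. Bu4NF at −20 °C then removes the triethylsilyl group, the alkoxide closes onto the ketone to give oxide 37, and the route is rejoined at 38.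

Step 21. The selenium ene reaction may attack C9′ or C4′ instead of C6′, over-oxidise to the enone, or show poor facial selectivity. The fallback sets out from 29. Allylic oxidation with CrO3·3,5-dimethylpyrazole is taken deliberately to the ketone level to give the 6′-oxo enone F4. Corey–Bakshi–Shibata reduction with (R)-Me-CBS oxazaborolidine and catecholborane then sets C6′ under reagent control, and the route comes back at 30.

Step 10. The hindered carboxylate dianion may act as a base (epoxide to allylic alcohol) or open the epoxide sluggishly and unselectively. The fallback sets out from 11 and uses a small linear nucleophile followed by carbonylative lactonisation. LiC≡CH·H2NCH2CH2NH2 in DMSO should open the epoxide anti at C7 to give the trans-7-ethynyl-8-hydroxy compound F5. PdCl2/thiourea-catalysed cyclocarbonylation under CO should convert F5 into the trans-fused α-methylene lactone alcohol F6. Ac2O/pyridine gives the acetate F7, and H2O2/pyridine oxidation with selenoxide elimination at C3 returns the route at 18.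

Further compounds
F1 | step 25 | methyl hemiketal from 33 (2-hydroxy-2-methyl-3,3-dichloro-hexahydrobenzofuran) | CC1(O)O[C@@H]2CC(C)=C([C@@H](C)CCCO[Si](C(C)C)(C(C)C)C(C)C)[C@@H](O[Si](C)(C)C(C)(C)C)[C@@H]2C1(Cl)Cl
F2 | step 25 | open-chain 11′,11′-dichloro methyl ketone with 8′-O-triethylsilyl and 6′-O-tert-butyldimethylsilyl ethers | CC(=O)C(Cl)(Cl)[C@H]1[C@H](O[Si](C)(C)C(C)(C)C)C([C@@H](C)CCCO[Si](C(C)C)(C(C)C)C(C)C)=C(C)C[C@H]1O[Si](CC)(CC)CC
F3 | step 25 | α-chloro ketone (4+3) cycloadduct (C12′ ketone, 8′-O-triethylsilyl) | C=C1C(=O)O[C@H]2C[C@H](C)[C@@]34CC(=O)[C@@](Cl)([C@H]5[C@H](O[Si](C)(C)C(C)(C)C)C([C@@H](C)CCCO[Si](C(C)C)(C(C)C)C(C)C)=C(C)C[C@H]5O[Si](CC)(CC)CC)[C@@H](C(C)=C3C[C@H]12)[C@H]4OC(C)=O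
F4 | step 21 | 6′-oxo enone from 29 (4-oxo lactone) | O=C1O[C@@H]2CC(C)=C([C@@H](C)CCCO[Si](C(C)C)(C(C)C)C(C)C)C(=O)[C@@H]2C1
F5 | step 10 | trans-7-ethynyl-8-hydroxy compound from 11 | C[C@H]1C[C@H](O)[C@@H](C#C)CC2=C1[C@H](O)C([Se]c4ccccc4)C2C
F6 | step 10 | 2β-hydroxy-3-(phenylselanyl)guaia-1(5),11(13)-dien-12,8α-olide | C=C1C(=O)O[C@H]2C[C@H](C)C3=C(C[C@H]12)C(C)C([Se]c4ccccc4)[C@H]3O
F7 | step 10 | 2-O-acetate of F6 | C=C1C(=O)O[C@H]2C[C@H](C)C3=C(C[C@H]12)C(C)C([Se]c4ccccc4)[C@H]3OC(C)=O
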